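**Retrosynthetic overview**
1. The last events are a global hydrogenolysis (six benzyl ethers and two blocking bromines on ring A) and, before it, an asymmetric transfer hydrogenation with dynamic kinetic resolution of a racemic flavan-3-one. C2–H is benzylic, O-substituted and α to the C3 ketone, so one reduction should set both stereocentres.
2. Ring C, the only ring that is made, is closed in one operation from an O-aryl α-acetoxybenzyl ether and the bis-silyl enediol ether of glycolaldehyde. C2–C3 forms by Mukaiyama-type addition to the O1=C2 oxocarbenium ion, C4–C4a by Friedel–Crafts closure, and a 1,2-hydride shift from C3 to C4 then gives the C3 ketone and the C4 methylene.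
3. Enabling feature: C2 lies between O1 and the electron-rich ring B, so it ionises easily as an acetal carbon. C4a is the ring A carbon flanked by O1 and the C5 hydroxyl and, once C6 and C8 carry bromine, the only free position of the phloroglucinol ring. The C3 oxygen next to benzylic C4 allows the redox-neutral hydride shift.
4. The precursor comes from desymmetrising mono-O-alkylation of 2,6-dibromo-3,5-dihydroxyphenyl tri-O-benzylgallate (phloroglucinol, tri-O-benzylgalloyl chloride, then dibromination). The 7-O-gallate is in place from the start and O5 stays a free phenol.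
5. One aryl unit is used twice: 3,4,5-tris(benzyloxy)benzoyl chloride gives the gallate, and 3,4,5-tris(benzyloxy)benzaldehyde gives C2 and ring B.

Key step: step 7

Assumption: 7, 8 and 14 are handled as racemates and 10 may contain the E isomer, because both features are erased before or in step 8; the (R,R) ligand is assumed to select the (2R)-ketone, and its mirror image is used without other change if a test reduction shows the opposite sense.

**Route**

Step 1
Reactants: 1 3,4,5-tris(benzyloxy)benzoic acid
Product: 2 3,4,5-tris(benzyloxy)benzoyl chloride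
Conditions: (COCl)2, DMF (cat.), CH2Cl2, 0 °C to rt
Reagents that add atoms: oxalyl chloride, ClC(=O)C(=O)Cl
Why: Acid chloride formation through Vilsmeier-type activation of the carboxylic acid by oxalyl chloride and catalytic DMF; no stereocentre is involved.

Step 2
Reactants: 2 3,4,5-tris(benzyloxy)benzoyl chloride, 3 phloroglucinol (benzene-1,3,5-triol)
Product: 4 3,5-dihydroxyphenyl 3,4,5-tris(benzyloxy)benzoate
Conditions: 3 (4 equiv), pyridine, THF, 0 °C
Reagents that add atoms: none
Why: Base-mediated O-acylation of a phenol by an acyl chloride, kept at the mono-ester stage by the excess of the triol, whose three hydroxyls are equivalent and whose water-soluble excess is washed out.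

Step 3
Reactants: 4 3,5-dihydroxyphenyl 3,4,5-tris(benzyloxy)benzoate
Product: 5 2,6-dibromo-3,5-dihydroxyphenyl 3,4,5-tris(benzyloxy)benzoate
Conditions: NBS (2.05 equiv), MeCN/CH2Cl2, −20 °C
Reagents that add atoms: N-bromosuccinimide, O=C1CCC(=O)N1Br
Why: Electrophilic aromatic bromination, which in 5-substituted resorcinols goes first to the two positions that are para to one hydroxyl and ortho to the other, so the carbon between the two hydroxyls (the later C4a) should stay free while the later C6 and C8 are blocked.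

Step 4
Reactants: 6 3,4,5-tris(benzyloxy)benzaldehyde
Product: 7 racemic chloro[3,4,5-tris(benzyloxy)phenyl]methyl acetate
Conditions: AcCl, ZnCl2 (5 mol%), CH2Cl2, 0 °C; used crude
Reagents that add atoms: acetyl chloride, CC(=O)Cl
Why: ZnCl2-catalysed addition of an acyl chloride across the aldehyde C=O (α-chloroalkyl ester formation); the new acetal-type carbon is racemic, which does not matter because it is ionised in step 7.

Step 5
Reactants: 5 2,6-dibromo-3,5-dihydroxyphenyl 3,4,5-tris(benzyloxy)benzoate, 7 racemic chloro[3,4,5-tris(benzyloxy)phenyl]methyl acetate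
Product: 8 racemic 3-{acetoxy[3,4,5-tris(benzyloxy)phenyl]methoxy}-2,6-dibromo-5-hydroxyphenyl 3,4,5-tris(benzyloxy)benzoate
Conditions: 7 (1.0 equiv), i-Pr2NEt, CH2Cl2, −20 to 0 °C
Reagents that add atoms: none
Why: O-alkylation of a phenol by an α-chloroalkyl ester (acyloxyalkyl ether formation, SN1-like at the benzylic acetal carbon); the two hydroxyls of 5 are equivalent, so mono-alkylation should give one constitutional isomer, with the new acetal carbon racemic.

Step 6
Reactants: 9 glycolaldehyde dimer (1,4-dioxane-2,5-diol)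
Product: 10 (Z)-1,2-bis(trimethylsilyloxy)ethene
Conditions: Me3SiCl, Et3N, DMF, 60 °C; distillation
Reagents that add atoms: chlorotrimethylsilane, C[Si](C)(C)Cl
Why: Silyl enol ether formation from an enolisable aldehyde under chlorosilane/amine conditions after thermal cracking of the dimer, together with O-silylation of the hydroxyl; the alkene geometry is of no consequence later.

Step 7
Reactants: 8 racemic 3-{acetoxy[3,4,5-tris(benzyloxy)phenyl]methoxy}-2,6-dibromo-5-hydroxyphenyl 3,4,5-tris(benzyloxy)benzoate, 10 (Z)-1,2-bis(trimethylsilyloxy)ethene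
Product: 14 racemic 6,8-dibromo-5-hydroxy-3-oxo-2-[3,4,5-tris(benzyloxy)phenyl]-3,4-dihydro-2H-chromen-7-yl 3,4,5-tris(benzyloxy)benzoate, via oxocarbenium triflate 11 (not isolated), via silyloxy aldehyde 12 (not isolated), via 3,4-bis(trimethylsilyloxy)flavan 13 (not isolated)
Conditions: 10 (1.3 equiv), Me3SiOTf (0.3 equiv), 4 Å MS, CH2Cl2, −78 to 0 °C; aq NaHCO3
Reagents that add atoms: none
Why: Proposed new method: Me3SiOTf silylates the acetate carbonyl of 8 so that acetate, not the electron-poor aryloxide, leaves and the O-aryl oxocarbenium ion 11 forms; the symmetric enediol ether 10 adds through either carbon to C2 (Mukaiyama-type addition to an acetal-derived cation, first new bond C2–C3) and gives the silyl-activated α-silyloxy aldehyde 12, whose carbonyl carbon is attacked by C4a of ring A (second new bond C4–C4a) to give 13. The closest known reaction type is the oxa-Povarov reaction, the formal [4+2] addition of O-aryl oxocarbenium ions to alkenes that gives chromans through the same two bonds, here run on a 1,2-dioxygenated alkene and ended by a pinacol-type step. Ring C is closed in a 6-exo-trig Friedel–Crafts mode, the carbonyl oxygen staying outside the new ring and the C4a=C8a bond of the arene inside it. The benzylic C4–OSiMe3 bond of 13 should then ionise, helped by O1 and the C5 hydroxyl, and a 1,2-hydride shift from C3 (semipinacol) gives the C3 ketone and the C4 methylene and releases Me3SiOTf again, so that the enediol carbons end at the ketone and methylene levels without any redox reagent. C2 is the only stereocentre of 14 and is left racemic on purpose, because it is enolisable and is set in step 8. The step needs site selectivity on ring A and chemoselective ionisation: C6 and C8 carry bromine, so C4a, flanked by O1 and the C5 hydroxyl, is the only free ring position (which also suppresses intermolecular arylation), and the acetate is the only Lewis-basic leaving group.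

Step 8
Reactants: 14 racemic 6,8-dibromo-5-hydroxy-3-oxo-2-[3,4,5-tris(benzyloxy)phenyl]-3,4-dihydro-2H-chromen-7-yl 3,4,5-tris(benzyloxy)benzoate
Product: 15 (2R,3R)-6,8-dibromo-3,5-dihydroxy-2-[3,4,5-tris(benzyloxy)phenyl]-3,4-dihydro-2H-chromen-7-yl 3,4,5-tris(benzyloxy)benzoate (2,3-cis)
Conditions: RuCl[(R,R)-TsDPEN](p-cymene) (2 mol%), HCO2H/Et3N (5:2), EtOAc, 25 °C, argon
Reagents that add atoms: none
Why: Asymmetric transfer hydrogenation with dynamic kinetic resolution, a known reaction type for α-aryl and α-aryloxy cyclic ketones: Et3N should racemise C2 through the enol faster than reduction, the catalyst should reduce the (2R)-ketone preferentially, and hydride is delivered to the C3 carbonyl face anti to the pseudo-equatorial C2 aryl group, which sets C3 as R and gives the cis (2R,3R)-alcohol.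

Step 9
Reactants: 15 (2R,3R)-6,8-dibromo-3,5-dihydroxy-2-[3,4,5-tris(benzyloxy)phenyl]-3,4-dihydro-2H-chromen-7-yl 3,4,5-tris(benzyloxy)benzoate
Product: 16 epigallocatechin 7-O-gallate, (2R,3R)-3,5-dihydroxy-2-(3,4,5-trihydroxyphenyl)-3,4-dihydro-2H-chromen-7-yl 3,4,5-trihydroxybenzoate
Conditions: H2 (1 atm), Pd(OH)2/C, NaOAc, THF/EtOAc/H2O, rt
Reagents that add atoms: none
Why: Heterogeneous catalytic hydrogenolysis should cleave the six benzyl ethers and the two aryl C–Br bonds in one operation, NaOAc taking up the HBr, while the aryl ester and the C2–O1 bond are kept as in the usual deprotection of benzylated catechin gallates; no stereocentre is touched.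

**Compound list**
1 | 3,4,5-tris(benzyloxy)benzoic acid | OC(=O)c1cc(OCc2ccccc2)c(OCc2ccccc2)c(OCc2ccccc2)c1 | starting material
2 | 3,4,5-tris(benzyloxy)benzoyl chloride | ClC(=O)c1cc(OCc2ccccc2)c(OCc2ccccc2)c(OCc2ccccc2)c1 | intermediate
3 | phloroglucinol (benzene-1,3,5-triol) | Oc1cc(O)cc(O)c1 | starting material
4 | 3,5-dihydroxyphenyl 3,4,5-tris(benzyloxy)benzoate | O=C(Oc1cc(O)cc(O)c1)c1cc(OCc2ccccc2)c(OCc2ccccc2)c(OCc2ccccc2)c1 | intermediate
5 | 2,6-dibromo-3,5-dihydroxyphenyl 3,4,5-tris(benzyloxy)benzoate | O=C(Oc1c(Br)c(O)cc(O)c1Br)c1cc(OCc2ccccc2)c(OCc2ccccc2)c(OCc2ccccc2)c1 | intermediate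
6 | 3,4,5-tris(benzyloxy)benzaldehyde | O=Cc1cc(OCc2ccccc2)c(OCc2ccccc2)c(OCc2ccccc2)c1 | starting material
7 | racemic chloro[3,4,5-tris(benzyloxy)phenyl]methyl acetate | CC(=O)OC(Cl)c1cc(OCc2ccccc2)c(OCc2ccccc2)c(OCc2ccccc2)c1 | intermediate
8 | racemic 3-{acetoxy[3,4,5-tris(benzyloxy)phenyl]methoxy}-2,6-dibromo-5-hydroxyphenyl 3,4,5-tris(benzyloxy)benzoate | CC(=O)OC(Oc1cc(O)c(Br)c(OC(=O)c2cc(OCc3ccccc3)c(OCc3ccccc3)c(OCc3ccccc3)c2)c1Br)c1cc(OCc2ccccc2)c(OCc2ccccc2)c(OCc2ccccc2)c1 | intermediate
9 | glycolaldehyde dimer (1,4-dioxane-2,5-diol) | OC1COC(O)CO1 | starting material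
10 | (Z)-1,2-bis(trimethylsilyloxy)ethene | C[Si](C)(C)O/C=C\O[Si](C)(C)C | intermediate
11 | O-aryl oxocarbenium triflate, ring A oxygen doubly bonded to the benzylic carbon of ring B | O=C(Oc1c(Br)c(O)cc([O+]=Cc2cc(OCc3ccccc3)c(OCc3ccccc3)c(OCc3ccccc3)c2)c1Br)c1cc(OCc2ccccc2)c(OCc2ccccc2)c(OCc2ccccc2)c1.[O-]S(=O)(=O)C(F)(F)F | intermediate (not isolated)
12 | 3-aryloxy-3-aryl-2-(trimethylsilyloxy)propanal, diastereomer mixture, racemic | O=CC(O[Si](C)(C)C)C(Oc1cc(O)c(Br)c(OC(=O)c2cc(OCc3ccccc3)c(OCc3ccccc3)c(OCc3ccccc3)c2)c1Br)c1cc(OCc2ccccc2)c(OCc2ccccc2)c(OCc2ccccc2)c1 | intermediate (not isolated)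
13 | 6,8-dibromo-5-hydroxy-3,4-bis(trimethylsilyloxy)-2-[3,4,5-tris(benzyloxy)phenyl]chroman-7-yl 3,4,5-tris(benzyloxy)benzoate, diastereomer mixture, racemic | C[Si](C)(C)OC1C(O[Si](C)(C)C)c2c(O)c(Br)c(OC(=O)c3cc(OCc4ccccc4)c(OCc4ccccc4)c(OCc4ccccc4)c3)c(Br)c2OC1c1cc(OCc2ccccc2)c(OCc2ccccc2)c(OCc2ccccc2)c1 | intermediate (not isolated)
14 | racemic 6,8-dibromo-5-hydroxy-3-oxo-2-[3,4,5-tris(benzyloxy)phenyl]-3,4-dihydro-2H-chromen-7-yl 3,4,5-tris(benzyloxy)benzoate | O=C1Cc2c(O)c(Br)c(OC(=O)c3cc(OCc4ccccc4)c(OCc4ccccc4)c(OCc4ccccc4)c3)c(Br)c2OC1c1cc(OCc2ccccc2)c(OCc2ccccc2)c(OCc2ccccc2)c1 | intermediate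
15 | (2R,3R)-6,8-dibromo-3,5-dihydroxy-2-[3,4,5-tris(benzyloxy)phenyl]-3,4-dihydro-2H-chromen-7-yl 3,4,5-tris(benzyloxy)benzoate | O=C(Oc1c(Br)c(O)c2c(c1Br)O[C@H](c1cc(OCc3ccccc3)c(OCc3ccccc3)c(OCc3ccccc3)c1)[C@H](O)C2)c1cc(OCc2ccccc2)c(OCc2ccccc2)c(OCc2ccccc2)c1 | intermediate
16 | epigallocatechin 7-O-gallate, (2R,3R)-3,5-dihydroxy-2-(3,4,5-trihydroxyphenyl)-3,4-dihydro-2H-chromen-7-yl 3,4,5-trihydroxybenzoate | O=C(Oc1cc(O)c2c(c1)O[C@H](c1cc(O)c(O)c(O)c1)[C@H](O)C2)c1cc(O)c(O)c(O)c1 | target

**Step count and risks**

Total step count: 9. Longest linear sequence: 7 steps (steps 1, 2, 3, 5, 7, 8, 9).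

Steps most likely to fail:

1. Step 7 (Proposed new method). What may go wrong: ionisation of the aryloxy C–O bond instead of the acetate; capture of the C4 cation by the enediol ether or by another ring A instead of the hydride shift; protodesilylation of the enediol ether by adventitious triflic acid; a stop at the 3,4-dioxygenated stage. Fallback with known chemistry only, setting out from 5 and 6 and coming back at 14: 6 is treated with HC≡CMgBr (THF, 0 °C) to give racemic 1-[3,4,5-tris(benzyloxy)phenyl]prop-2-yn-1-ol F1, which makes C2–C3 by acetylide addition. Mono-Mitsunobu etherification of 5 with F1 (PPh3, DIAD, THF, 0 °C) gives the aryl propargyl ether F2. Gold-catalysed alkyne oxidation (Ph3PAuNTf2, 3,5-dichloropyridine N-oxide, ClCH2CH2Cl, rt), the known way from aryl propargyl ethers to chroman-3-ones, forms an α-oxo gold carbene that attacks C4a, the only free position of ring A, and gives 14.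

2. Step 8. What may go wrong: racemisation at C2 that is too slow relative to reduction; a low level or the wrong sense of enantioface selection on a ketone that carries no aryl group on the carbonyl carbon; slow turnover in the presence of the acidic phenol. Fallback setting out from 14 and coming back at 15: LiBH(s-Bu)3 (THF, −78 °C) reduces the ketone from the face anti to the C2 aryl group and gives the racemic cis-alcohol, that is 15 together with its (2S,3S)-enantiomer F3. Preparative chromatography on a chiral stationary phase separates the two, and F3 is returned to 14 by Dess–Martin oxidation, so the material re-enters the route.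

3. Step 9. What may go wrong: slow or incomplete hydrodebromination; inhibition of the catalyst by bromide; hydrogenolytic opening of the benzylic C2–O1 bond on prolonged exposure; acid-induced damage if HBr is not buffered. Fallback setting out from 15 and coming back at 16: radical debromination first (Bu3SnH, AIBN, toluene, 80 °C) gives the bromine-free hexabenzyl ether (2R,3R)-3,5-dihydroxy-2-[3,4,5-tris(benzyloxy)phenyl]-3,4-dihydro-2H-chromen-7-yl 3,4,5-tris(benzyloxy)benzoate F4. Hydrogenolysis under neutral conditions (H2, Pd(OH)2/C, THF/MeOH, rt) then removes the benzyl groups and gives 16.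

Further compounds
F1 | step 7 | racemic 1-[3,4,5-tris(benzyloxy)phenyl]prop-2-yn-1-ol | C#CC(O)c1cc(OCc2ccccc2)c(OCc2ccccc2)c(OCc2ccccc2)c1
F2 | step 7 | racemic 2,6-dibromo-5-hydroxy-3-({1-[3,4,5-tris(benzyloxy)phenyl]prop-2-yn-1-yl}oxy)phenyl 3,4,5-tris(benzyloxy)benzoate | C#CC(Oc1cc(O)c(Br)c(OC(=O)c2cc(OCc3ccccc3)c(OCc3ccccc3)c(OCc3ccccc3)c2)c1Br)c1cc(OCc2ccccc2)c(OCc2ccccc2)c(OCc2ccccc2)c1
F3 | step 8 | (2S,3S)-6,8-dibromo-3,5-dihydroxy-2-[3,4,5-tris(benzyloxy)phenyl]-3,4-dihydro-2H-chromen-7-yl 3,4,5-tris(benzyloxy)benzoate | O=C(Oc1c(Br)c(O)c2c(c1Br)O[C@@H](c1cc(OCc3ccccc3)c(OCc3ccccc3)c(OCc3ccccc3)c1)[C@@H](O)C2)c1cc(OCc2ccccc2)c(OCc2ccccc2)c(OCc2ccccc2)c1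
F4 | step 9 | (2R,3R)-3,5-dihydroxy-2-[3,4,5-tris(benzyloxy)phenyl]-3,4-dihydro-2H-chromen-7-yl 3,4,5-tris(benzyloxy)benzoate | O=C(Oc1cc(O)c2c(c1)O[C@H](c1cc(OCc3ccccc3)c(OCc3ccccc3)c(OCc3ccccc3)c1)[C@H](O)C2)c1cc(OCc2ccccc2)c(OCc2ccccc2)c(OCc2ccccc2)c1
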